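1. A stirred vessel at constant volume holds substrate and reagent, and one of them may be fed in; the flasks, the readings and the questions stand here.

| flask | substrate | reagent | remark | time |
|---|---|---|---|---|
| north | 0.20 M | 1.05 equiv | run made earlier |  |
| east | 0.13 M | 1.05 equiv | run made earlier |  |
| north-west | 0.30 M | 1.05 equiv | run made earlier |  |
| south-west | 0.20 M | 0.53 equiv | run made earlier |  |
| Tuesday's | 0.20 M (fed, over 50 min) | 1.05 equiv | all else is in the flask from the start; the feed brings no volume worth counting | 1.0 h |
| Wednesday's | 0.20 M | 1.05 equiv (fed, over 50 min) | all else is in the flask from the start; the feed brings no volume worth counting | 1.0 h |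
| Sunday's | 0.20 M | 1.05 equiv | everything together at the start | 1.0 h |

| run | time / min | mono adduct / % | bis adduct / % | substrate / % |
|---|---|---|---|---|
| north | 3.00 | 8.9 | 1.1 | 83.5 |
| north | 10.0 | 18.1 | 7.9 | 59.8 |
| north | 15.0 | 19.8 | 11.6 | 49.8 |
| north | 25.0 | 21.5 | 18.8 | 36.6 |
| north | 40.0 | 20.2 | 25.0 | 26.0 |
| east | 6.00 | 10.7 | 2.4 | 79.4 |
| east | 10.0 | 14.4 | 4.2 | 69.9 |
| east | 20.0 | 19.2 | 10.5 | 52.9 |
| east | 40.0 | 20.9 | 19.8 | 36.4 |
| east | 80.0 | 19.3 | 28.3 | 21.7 |
| north-west | 6.00 | 17.4 | 6.4 | 62.4 |
| north-west | 10.0 | 20.1 | 11.9 | 48.9 |
| north-west | 20.0 | 20.8 | 21.8 | 32.5 |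
| north-west | 40.0 | 19.0 | 29.5 | 19.4 |
| north-west | 80.0 | 17.1 | 34.5 | 10.0 |
| south-west | 6.00 | 8.6 | 1.1 | 85.3 |
| south-west | 20.0 | 15.8 | 4.8 | 64.9 |
| south-west | 30.0 | 16.8 | 6.4 | 58.0 |
| south-west | 50.0 | 18.4 | 9.1 | 49.8 |
| south-west | 80.0 | 18.2 | 9.8 | 43.3 |

(readings scatter by 0.5 percentage points)



- the flask that comes out highest in share of mono adduct in mono adduct plus bis adduct, or "all alike" when all lie within 1.5 percentage points (Tuesday's / Wednesday's / Sunday's / all alike)
- share of mono adduct in mono adduct plus bis adduct at the end, Tuesday's
- share of mono adduct in mono adduct plus bis adduct at the end, Wednesday's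
- share of mono adduct in mono adduct plus bis adduct at the end, Sunday's

2. The fastest rung is the substrate clock. Let a be the fraction of the substrate charge still present. With near-equal charges a falls as 1/(1+t/τ), and the north reading at 10.0 min gives τ = 14.9 min.

3. The next rung is the crossing, where loss of mono adduct overtakes its formation, and it comes later than τ. North reads its highest mono adduct at 25.0 min, east at 40.0 min, yet a stands at 36.6% and 36.4%. At those readings the selectivity, the share of mono adduct in mono adduct plus bis adduct, stands at 53.3% in north and 51.4% in east, both charged with 1.05 equiv of reagent, so at this reagent charge the share is read against a and not the clock. South-west, charged with 0.53 equiv, stands apart with a share of 65.0% at a = 43.3%, so the reading holds the reagent charge fixed. Beyond north's highest mono adduct, the ratio of the fall in share to the fall in a is 0.817, the gauge, taken for flasks with substrate in from the start and 1.05 equiv of reagent.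

4. The slowest rungs are the feed and the end. Sunday's reaches a = 19.9%, so the gauge gives 39.7%. Wednesday's reagent arrives on average halfway through the feed, which leaves 35.0 min of clock, a = 29.8% and a share of 47.7%. Tuesday's lies outside the gauge; its mono adduct forms beside the full reagent charge, so this reckoning puts it under Wednesday's.

5. The forecast, a little higher for Wednesday's, names Wednesday's with 42% (34% to 50%) for Tuesday's, 50% (45% to 57%) for Wednesday's and 40% (37.5% to 43%) for Sunday's, on the ground that “the product path versus substrate matches batch”.

6. The flasks give 38.2% for Tuesday's, 48.0% for Wednesday's and 38.7% for Sunday's, so Wednesday's comes out highest.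

    substrate + reagent → mono adduct + by-product (k = 0.190 L mol⁻¹ min⁻¹)
    substrate + reagent → other mono adduct + by-product (k = 0.120 L mol⁻¹ min⁻¹)
    reagent + mono adduct → bis adduct + by-product (k = 0.340 L mol⁻¹ min⁻¹)
    reagent + other mono adduct → bis adduct + by-product (k = 0.170 L mol⁻¹ min⁻¹)
    substrate + by-product → side product (k = 0.0530 L mol⁻¹ min⁻¹)

7. Wednesday's ended with a = 31.3%, where the gauge reads 49.0% against 48.0%, although 16.7% of other mono adduct and 10.4% of side product stood unread in that flask. The neighbour of Wednesday's charged with 0.34 M ended at a = 21.1%, where the gauge reads 40.6%, and it gave 39.9%. Tuesday's, at a = 35%, sits 14 percentage points under the gauge, and its gap to Wednesday's comes in part from reagent turning mono adduct into bis adduct: with that step taken away, the gap falls from 9.9 points to 3.8 points.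

The data stem from a simulated flask with made-up constants, noise included.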